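**Retrosynthetic overview**
- The six aryl C–Br bonds are made last, by exhaustive bromination of N,N'-bis(3,4-dihydroxybenzyl)urea, where every free ring position is ortho or para to a catechol OH.
- The catechols come from methyl ethers (BBr3), and the urea carbonyl from CDI plus two molecules of 3,4-dimethoxybenzylamine.
- The amine comes from its phthalimide. The key ArC–CH2N bond is made by an intermolecular aromatic Mannich-type amidoalkylation (Tscherniac–Einhorn) of veratrole with the N-acyliminium ion from N-(hydroxymethyl)phthalimide.
- No ring is formed at any stage; both benzene rings come from veratrole.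

Assumption: the target has no stereocentres (it is achiral), so "single enantiomer" is taken to mean the compound exactly as drawn and no stereocontrol is needed.

**Route**

Step 1
Reactants: 1 veratrole (1,2-dimethoxybenzene, 3 equiv); 2 N-(hydroxymethyl)phthalimide
Product: 4 N-(3,4-dimethoxybenzyl)phthalimide, via N-acyliminium ion 3 (not isolated)
Conditions: MeSO3H (3 equiv), CH2Cl2, 0 °C → rt
Reagents that add atoms: none
Why: Acid ionises 2 with loss of water to the N-acyliminium ion 3, which electron-rich veratrole attacks intermolecularly para to a methoxy group (Tscherniac–Einhorn amidoalkylation, an aromatic Mannich-type reaction), and the excess of arene suppresses double substitution.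

Step 2
Reactants: 4 N-(3,4-dimethoxybenzyl)phthalimide
Product: 5 3,4-dimethoxybenzylamine
Conditions: N2H4·H2O (3 equiv), EtOH, reflux
Reagents that add atoms: none
Why: Ing–Manske hydrazinolysis of the Gabriel-type phthalimide releases the primary amine and insoluble phthalhydrazide, and the aryl methyl ethers are inert to hydrazine.

Step 3
Reactants: 5 3,4-dimethoxybenzylamine (2 equiv)
Product: 7 N,N'-bis(3,4-dimethoxybenzyl)urea, via carbamoylimidazole 6 (not isolated)
Conditions: CDI (0.5 equiv), THF, rt → 60 °C
Reagents that add atoms: 1,1'-carbonyldiimidazole (CDI), O=C(n1ccnc1)n1ccnc1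
Why: Carbonylative urea formation: one amine acylates on CDI to give carbamoylimidazole 6, and on warming the second amine displaces imidazole to give the symmetrical urea, which precipitates.

Step 4
Reactants: 7 N,N'-bis(3,4-dimethoxybenzyl)urea
Product: 8 N,N'-bis(3,4-dihydroxybenzyl)urea
Conditions: BBr3 (8 equiv), CH2Cl2, −78 °C → rt; then ice/H2O
Reagents that add atoms: none
Why: Lewis-acid ether cleavage (BBr3 O-demethylation) removes all four methyl groups as bromomethane, and O-complexation of the ring oxygens disfavours ionisation of the benzylic C–N bond at low temperature.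

Step 5
Reactants: 8 N,N'-bis(3,4-dihydroxybenzyl)urea
Product: 9 N,N'-bis(2,3,6-tribromo-4,5-dihydroxybenzyl)urea (target)
Conditions: Br2 (6.3 equiv), AcOH, 15 °C → rt, dark; aq NaHSO3 work-up
Reagents that add atoms: bromine, BrBr
Why: Electrophilic aromatic bromination replaces every ring C–H, since all three free positions of each ring are ortho or para to a catechol hydroxyl, so no catalyst is needed and no regiochemical choice arises.

**Compound list**
1 | veratrole (1,2-dimethoxybenzene) | COc1ccccc1OC | starting material
2 | N-(hydroxymethyl)phthalimide | O=C1N(CO)C(=O)c2ccccc12 | starting material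
3 | N-methylidenephthalimidium (N-acyliminium) ion | C=[N+]1C(=O)c2ccccc2C1=O | intermediate
4 | N-(3,4-dimethoxybenzyl)phthalimide | COc1ccc(CN2C(=O)c3ccccc3C2=O)cc1OC | intermediate
5 | 3,4-dimethoxybenzylamine | COc1ccc(CN)cc1OC | intermediate
6 | N-(3,4-dimethoxybenzyl)-1H-imidazole-1-carboxamide | COc1ccc(CNC(=O)n2ccnc2)cc1OC | intermediate
7 | N,N'-bis(3,4-dimethoxybenzyl)urea | COc1ccc(CNC(=O)NCc2ccc(OC)c(OC)c2)cc1OC | intermediate
8 | N,N'-bis(3,4-dihydroxybenzyl)urea | O=C(NCc1ccc(O)c(O)c1)NCc1ccc(O)c(O)c1 | intermediate
9 | N,N'-bis(2,3,6-tribromo-4,5-dihydroxybenzyl)urea | O=C(NCc1c(Br)c(O)c(O)c(Br)c1Br)NCc1c(Br)c(O)c(O)c(Br)c1Br | target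

**Totals**
Total step count: 5. Longest linear sequence: 5 steps (1 → 4 → 5 → 7 → 8 → 9).

**Steps most likely to fail, and fallbacks**

Step 1 may give 4,5-bis(phthalimidomethyl)veratrole, or the electron-rich benzyl imide 4 may ionise in the acid and give diarylmethanes. The fallback sets out from 1 and keeps the same bond construction with a less ionisable nitrogen partner. Veratrole is amidoalkylated with 2-chloro-N-(hydroxymethyl)acetamide in AcOH containing H2SO4 at 10–20 °C to give 2-chloro-N-(3,4-dimethoxybenzyl)acetamide F1. This secondary amide is then hydrolysed in 6 M aqueous HCl/AcOH at reflux and the mixture is basified with aqueous NaOH. The sequence comes back to the route at amine 5, bypassing 4 and the hydrazinolysis.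

Step 4 may cleave the electron-rich benzyl–urea C–N bond with BBr3, or demethylate incompletely on the Lewis-basic urea. The fallback sets out from 5 and removes the methyl groups before the urea exists. Refluxing 48% aqueous HBr converts 5 into 3,4-dihydroxybenzylammonium bromide F2, in which the nitrogen is protected as its salt. F2 is then coupled under argon with N,N'-disuccinimidyl carbonate (0.5 equiv) and Et3N (2 equiv per F2) in DMF at 0 °C → rt. The amine is far more nucleophilic than the neutral catechol, so acylation is N-selective. The sequence comes back to the route at 8.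

Step 5 may suffer ipso attack, acid cleavage of the p-hydroxybenzyl–urea bond by the HBr formed, or incomplete hexabromination. The fallback sets out from 4 and brominates before the urea is built, on the robust imide:
- BBr3 in CH2Cl2 (−78 °C → rt) gives N-(3,4-dihydroxybenzyl)phthalimide F3.
- Br2 (3.2 equiv) in AcOH at rt gives N-(2,3,6-tribromo-4,5-dihydroxybenzyl)phthalimide F4.
- Base-free re-methylation of the acidic bromophenols with trimethylsilyldiazomethane in MeOH/toluene gives N-(2,3,6-tribromo-4,5-dimethoxybenzyl)phthalimide F5.
- Hydrazinolysis in EtOH at reflux gives 2,3,6-tribromo-4,5-dimethoxybenzylamine F6.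
- CDI (0.5 equiv) in THF at 60 °C gives N,N'-bis(2,3,6-tribromo-4,5-dimethoxybenzyl)urea F7.
- BBr3 in CH2Cl2 then demethylates F7, whose electron-poor rings resist benzylic ionisation.

The sequence comes back to the route at target 9.

**Further compounds**
F1 | step 1 | 2-chloro-N-(3,4-dimethoxybenzyl)acetamide | COc1ccc(CNC(=O)CCl)cc1OC
F2 | step 4 | 3,4-dihydroxybenzylammonium bromide | [NH3+]Cc1ccc(O)c(O)c1.[Br-]
F3 | step 5 | N-(3,4-dihydroxybenzyl)phthalimide | O=C1c2ccccc2C(=O)N1Cc1ccc(O)c(O)c1
F4 | step 5 | N-(2,3,6-tribromo-4,5-dihydroxybenzyl)phthalimide | O=C1c2ccccc2C(=O)N1Cc1c(Br)c(O)c(O)c(Br)c1Br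
F5 | step 5 | N-(2,3,6-tribromo-4,5-dimethoxybenzyl)phthalimide | COc1c(OC)c(Br)c(CN2C(=O)c3ccccc3C2=O)c(Br)c1Br
F6 | step 5 | 2,3,6-tribromo-4,5-dimethoxybenzylamine | COc1c(OC)c(Br)c(CN)c(Br)c1Br
F7 | step 5 | N,N'-bis(2,3,6-tribromo-4,5-dimethoxybenzyl)urea | COc1c(OC)c(Br)c(CNC(=O)NCc2c(Br)c(Br)c(OC)c(OC)c2Br)c(Br)c1Br
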